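**Plan**

- Numbering used here: oxolane O1, C2 (4-hydroxy-3,5-dimethoxyphenyl), C3 (Me), C4 (Me), C5 (3,4-dimethoxyphenyl). Retrosynthesis: the O-benzyl group is removed last, and the cis C3/C4 methyls are traced back to a cis-fused γ-lactone (C3–CH2–O–C(=O)–C4) carrying an extra CO2Me on C4. O1–C2 and C4–C5 are then cut together, in a formal (3+2) between 3,4-dimethoxybenzaldehyde (C5=O1) and a donor–acceptor cyclopropane C2–C3–C4.
- Enabling feature: the para-oxygenated aryl ring on C2 stabilises positive charge at C2, and C4, whose methyl is carried as a lactone carbonyl flanked by an ester, is a stabilised carbanion. The C2–C4 bond of a cyclopropane is therefore a latent 1,3-dipole.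
- Forward order: Z-cinnamyl silyl ether, then the cyclopropane, then the temporary lactone ring (3-oxabicyclo[3.1.0]hexanone), then the oxolane ring by the (3+2). After that the ester is removed, the lactone is reduced to two CH2OH groups, these are deoxygenated to the two methyls, and the benzyl group is cleaved.
- Stereochemistry: C3 and the precursor configuration of C2 come from catalyst-controlled cyclopropanation of a Z-olefin; C2 is set by inversion in the cycloaddition; C5 by the 2,5-cis mode of ring closure; C4 by the obligatory cis fusion of the temporary lactone.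

Key step: step 6

Remark: O-benzylsyringaldehyde, the Still–Gennari phosphonate, the malonate-derived phenyliodonium ylide and veratraldehyde are taken as purchasable; the antipode of the chiral ligand in step 4 is chosen to give the cyclopropane configuration shown.

**Route**

Step 1
Reactants: 1 4-(benzyloxy)-3,5-dimethoxybenzaldehyde; 2 methyl bis(2,2,2-trifluoroethyl)phosphonoacetate
Product: 3 methyl (2Z)-3-[4-(benzyloxy)-3,5-dimethoxyphenyl]prop-2-enoate
Conditions: KHMDS, 18-crown-6, THF, −78 °C
Reagents that add atoms: none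
Why: Still–Gennari olefination, in which the electron-poor phosphonate makes elimination from the kinetic oxaphosphetane fast, so the Z-enoate should predominate; this geometry later becomes the cis relation of aryl and CH2O on the cyclopropane.

Step 2
Reactants: 3 methyl (2Z)-3-[4-(benzyloxy)-3,5-dimethoxyphenyl]prop-2-enoate
Product: 4 (2Z)-3-[4-(benzyloxy)-3,5-dimethoxyphenyl]prop-2-en-1-ol
Conditions: DIBAL-H (2.5 equiv), CH2Cl2, −78 °C; Rochelle salt work-up
Reagents that add atoms: none
Why: DIBAL-H 1,2-reduction of the enoate to the allylic alcohol should leave the Z-olefin and the benzyl ether untouched.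

Step 3
Reactants: 4 (2Z)-3-[4-(benzyloxy)-3,5-dimethoxyphenyl]prop-2-en-1-ol
Product: 5 tert-butyl{[(2Z)-3-[4-(benzyloxy)-3,5-dimethoxyphenyl]prop-2-en-1-yl]oxy}dimethylsilane
Conditions: TBSCl, imidazole, DMF, 0 °C to rt
Reagents that add atoms: tert-butyldimethylsilyl chloride, CC(C)(C)[Si](C)(C)Cl
Why: Standard silylation of a primary alcohol; the silyl ether prevents O–H insertion of the copper carbene in step 4.

Step 4
Reactants: 5 tert-butyl{[(2Z)-3-[4-(benzyloxy)-3,5-dimethoxyphenyl]prop-2-en-1-yl]oxy}dimethylsilane; 6 dimethyl 2-(phenyl-λ3-iodanylidene)propanedioate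
Product: 7 dimethyl (2S,3S)-2-[4-(benzyloxy)-3,5-dimethoxyphenyl]-3-{[(tert-butyldimethylsilyl)oxy]methyl}cyclopropane-1,1-dicarboxylate (aryl cis to CH2OTBS)
Conditions: Cu(MeCN)4PF6 (cat.), chiral side-arm bis(oxazoline) ligand (cat.), 4 Å MS, toluene, 0 °C to rt
Reagents that add atoms: none
Why: Copper-carbene cyclopropanation of a cis-1,2-disubstituted olefin with a malonate iodonium ylide is concerted and stereospecific, so aryl and CH2OTBS should stay cis, while the chiral bis(oxazoline)–Cu(I) complex selects the olefin face and thereby sets C2 and C3.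

Step 5
Reactants: 7 dimethyl (2S,3S)-2-[4-(benzyloxy)-3,5-dimethoxyphenyl]-3-{[(tert-butyldimethylsilyl)oxy]methyl}cyclopropane-1,1-dicarboxylate
Product: 9 methyl (1R,5S,6S)-6-[4-(benzyloxy)-3,5-dimethoxyphenyl]-2-oxo-3-oxabicyclo[3.1.0]hexane-1-carboxylate (aryl endo), via hydroxymethyl cyclopropane diester 8 (not isolated)
Conditions: CSA (cat.), MeOH, rt
Reagents that add atoms: none
Why: Acid-catalysed methanolysis of the silyl ether frees the alcohol, which should lactonise (5-exo-trig acyl substitution) onto the only ester on its face of the cyclopropane, so that the two esters are differentiated and C1 becomes a defined stereocentre.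

Step 6
Reactants: 9 methyl (1R,5S,6S)-6-[4-(benzyloxy)-3,5-dimethoxyphenyl]-2-oxo-3-oxabicyclo[3.1.0]hexane-1-carboxylate; 10 3,4-dimethoxybenzaldehyde
Product: 12 methyl (3aS,4R,6R,6aS)-4-[4-(benzyloxy)-3,5-dimethoxyphenyl]-6-(3,4-dimethoxyphenyl)-1-oxotetrahydro-1H,3H-furo[3,4-c]furan-6a(6H)-carboxylate, via ring-opened oxocarbenium lactone-enolate zwitterion 11 (not isolated)
Conditions: Sn(OTf)2 (10 mol %), CH2Cl2, rt, excess of 10
Reagents that add atoms: none
Why: Sn(OTf)2 chelates the lactone and ester carbonyl groups on C1, the aldehyde oxygen attacks the benzylic C6 in an SN2-like manner and cleaves the C1–C6 bond with inversion to give the oxocarbenium/lactone-enolate 11, and the enolate carbon then adds to the oxocarbenium carbon. The closest known reaction type is the Lewis-acid-catalysed (3+2) cycloaddition of 2-arylcyclopropane-1,1-dicarboxylates with aldehydes, which gives 2,5-cis-tetrahydrofurans. The O–C bond arises by intermolecular substitution, and the oxolane ring then closes by a 5-(enolexo)-endo-trig aldol-type attack on the cationic C=O+ unit. C4 is set by the inversion, so that the aryl group, cis to CH2O in 9, ends trans to it; C6 is set by an envelope transition state in which the aryl group of the E-oxocarbenium ion lies pseudo-equatorial on the convex face (2,5-cis); C6a is set by the lactone tether, which allows only cis fusion; C3a is carried through unchanged. The step needs stereospecific opening instead of ionisation and cleavage of C1–C6 instead of C1–C5: the first should be secured by two-point chelation and by a donor of only moderate strength (the 4-benzyloxy group is twisted out of conjugation by its two ortho methoxy groups), the second by the aryl donor on C6 and by the better overlap of the external cyclopropane bond with the lactone carbonyl.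

Step 7
Reactants: 12 methyl (3aS,4R,6R,6aS)-4-[4-(benzyloxy)-3,5-dimethoxyphenyl]-6-(3,4-dimethoxyphenyl)-1-oxotetrahydro-1H,3H-furo[3,4-c]furan-6a(6H)-carboxylate
Product: 13 (3aS,4R,6S,6aS)-4-[4-(benzyloxy)-3,5-dimethoxyphenyl]-6-(3,4-dimethoxyphenyl)tetrahydro-1H,3H-furo[3,4-c]furan-1-one
Conditions: LiCl, H2O, DMSO, 140–150 °C
Reagents that add atoms: none
Why: Krapcho dealkoxycarbonylation (chloride attack on the ester methyl group, decarboxylation, protonation of the lactone enolate); protonation can only give the cis-fused bicycle, which fixes C6a with its hydrogen cis to H-3a.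

Step 8
Reactants: 13 (3aS,4R,6S,6aS)-4-[4-(benzyloxy)-3,5-dimethoxyphenyl]-6-(3,4-dimethoxyphenyl)tetrahydro-1H,3H-furo[3,4-c]furan-1-one
Product: 14 [(2R,3S,4R,5S)-2-[4-(benzyloxy)-3,5-dimethoxyphenyl]-5-(3,4-dimethoxyphenyl)oxolane-3,4-diyl]dimethanol
Conditions: LiAlH4, THF, 0 °C to rt
Reagents that add atoms: none
Why: LiAlH4 reduction of the lactone to the 1,4-diol touches no stereocentre and delivers the two cis CH2OH groups that stand for the two methyls.

Step 9
Reactants: 14 [(2R,3S,4R,5S)-2-[4-(benzyloxy)-3,5-dimethoxyphenyl]-5-(3,4-dimethoxyphenyl)oxolane-3,4-diyl]dimethanol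
Product: 15 [(2R,3S,4R,5S)-2-[4-(benzyloxy)-3,5-dimethoxyphenyl]-5-(3,4-dimethoxyphenyl)oxolane-3,4-diyl]bis(methylene) dimethanesulfonate
Conditions: MsCl (excess), Et3N, CH2Cl2, −20 to 0 °C
Reagents that add atoms: methanesulfonyl chloride, CS(=O)(=O)Cl
Why: Sulfene-type mesylation of primary alcohols is fast at low temperature, so with excess reagent both oxygens should be capped before the mono-mesylate can etherify.

Step 10
Reactants: 15 [(2R,3S,4R,5S)-2-[4-(benzyloxy)-3,5-dimethoxyphenyl]-5-(3,4-dimethoxyphenyl)oxolane-3,4-diyl]bis(methylene) dimethanesulfonate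
Product: 16 (2R,3R,4S,5S)-2-[4-(benzyloxy)-3,5-dimethoxyphenyl]-5-(3,4-dimethoxyphenyl)-3,4-dimethyloxolane
Conditions: LiEt3BH, THF, 0 °C to rt
Reagents that add atoms: none
Why: SN2 hydride displacement of primary sulfonates by LiEt3BH should convert both CH2OMs groups into methyls without involving the ring stereocentres (the descriptors at C3 and C4 change only through the priority rules).

Step 11
Reactants: 16 (2R,3R,4S,5S)-2-[4-(benzyloxy)-3,5-dimethoxyphenyl]-5-(3,4-dimethoxyphenyl)-3,4-dimethyloxolane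
Product: 17 4-[(2R,3R,4S,5S)-5-(3,4-dimethoxyphenyl)-3,4-dimethyloxolan-2-yl]-2,6-dimethoxyphenol
Conditions: H2 (1 atm), 10% Pd/C, EtOAc, rt
Reagents that add atoms: none
Why: Hydrogenolysis of the aryl benzyl ether frees the phenol, and under these mild conditions the hindered 2-aryl-oxolane C–O bonds should be retained.

**Compound list**

1 | 4-(benzyloxy)-3,5-dimethoxybenzaldehyde | O=Cc1cc(OC)c(OCc2ccccc2)c(OC)c1 | starting material
2 | methyl bis(2,2,2-trifluoroethyl)phosphonoacetate | COC(=O)CP(=O)(OCC(F)(F)F)OCC(F)(F)F | starting material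
3 | methyl (2Z)-3-[4-(benzyloxy)-3,5-dimethoxyphenyl]prop-2-enoate | COC(=O)/C=C\c1cc(OC)c(OCc2ccccc2)c(OC)c1 | intermediate
4 | (2Z)-3-[4-(benzyloxy)-3,5-dimethoxyphenyl]prop-2-en-1-ol | OC/C=C\c1cc(OC)c(OCc2ccccc2)c(OC)c1 | intermediate
5 | tert-butyl{[(2Z)-3-[4-(benzyloxy)-3,5-dimethoxyphenyl]prop-2-en-1-yl]oxy}dimethylsilane | CC(C)(C)[Si](C)(C)OC/C=C\c1cc(OC)c(OCc2ccccc2)c(OC)c1 | intermediate
6 | dimethyl 2-(phenyl-λ3-iodanylidene)propanedioate (malonate phenyliodonium ylide) | COC(=O)[C-]([I+]c1ccccc1)C(=O)OC | starting material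
7 | dimethyl (2S,3S)-2-[4-(benzyloxy)-3,5-dimethoxyphenyl]-3-{[(tert-butyldimethylsilyl)oxy]methyl}cyclopropane-1,1-dicarboxylate | COC(=O)C1(C(=O)OC)[C@H](c2cc(OC)c(OCc3ccccc3)c(OC)c2)[C@@H]1CO[Si](C)(C)C(C)(C)C | intermediate
8 | dimethyl (2S,3S)-2-[4-(benzyloxy)-3,5-dimethoxyphenyl]-3-(hydroxymethyl)cyclopropane-1,1-dicarboxylate | COC(=O)C1(C(=O)OC)[C@H](c2cc(OC)c(OCc3ccccc3)c(OC)c2)[C@@H]1CO | intermediate
9 | methyl (1R,5S,6S)-6-[4-(benzyloxy)-3,5-dimethoxyphenyl]-2-oxo-3-oxabicyclo[3.1.0]hexane-1-carboxylate | COC(=O)[C@]12C(=O)OC[C@H]1[C@H]2c1cc(OC)c(OCc2ccccc2)c(OC)c1 | intermediate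
10 | 3,4-dimethoxybenzaldehyde | COc1ccc(C=O)cc1OC | starting material
11 | ring-opened zwitterion: (E)-oxocarbenium ion of 10 bound through oxygen to the benzylic carbon, lactone enolate at the former C1 | COC(=O)C1=C([O-])OC[C@H]1[C@H](c1cc(OC)c(OCc2ccccc2)c(OC)c1)[O+]=Cc1ccc(OC)c(OC)c1 | intermediate
12 | methyl (3aS,4R,6R,6aS)-4-[4-(benzyloxy)-3,5-dimethoxyphenyl]-6-(3,4-dimethoxyphenyl)-1-oxotetrahydro-1H,3H-furo[3,4-c]furan-6a(6H)-carboxylate | COC(=O)[C@]12C(=O)OC[C@H]1[C@H](c1cc(OC)c(OCc3ccccc3)c(OC)c1)O[C@@H]2c1ccc(OC)c(OC)c1 | intermediate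
13 | (3aS,4R,6S,6aS)-4-[4-(benzyloxy)-3,5-dimethoxyphenyl]-6-(3,4-dimethoxyphenyl)tetrahydro-1H,3H-furo[3,4-c]furan-1-one | O=C1OC[C@H]2[C@H](c3cc(OC)c(OCc4ccccc4)c(OC)c3)O[C@H](c3ccc(OC)c(OC)c3)[C@@H]12 | intermediate
14 | [(2R,3S,4R,5S)-2-[4-(benzyloxy)-3,5-dimethoxyphenyl]-5-(3,4-dimethoxyphenyl)oxolane-3,4-diyl]dimethanol | OC[C@H]1[C@H](c2cc(OC)c(OCc3ccccc3)c(OC)c2)O[C@H](c2ccc(OC)c(OC)c2)[C@H]1CO | intermediate
15 | [(2R,3S,4R,5S)-2-[4-(benzyloxy)-3,5-dimethoxyphenyl]-5-(3,4-dimethoxyphenyl)oxolane-3,4-diyl]bis(methylene) dimethanesulfonate | CS(=O)(=O)OC[C@H]1[C@H](c2cc(OC)c(OCc3ccccc3)c(OC)c2)O[C@H](c2ccc(OC)c(OC)c2)[C@H]1COS(C)(=O)=O | intermediate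
16 | (2R,3R,4S,5S)-2-[4-(benzyloxy)-3,5-dimethoxyphenyl]-5-(3,4-dimethoxyphenyl)-3,4-dimethyloxolane | C[C@H]1[C@H](c2cc(OC)c(OCc3ccccc3)c(OC)c2)O[C@H](c2ccc(OC)c(OC)c2)[C@H]1C | intermediate
17 | 4-[(2R,3R,4S,5S)-5-(3,4-dimethoxyphenyl)-3,4-dimethyloxolan-2-yl]-2,6-dimethoxyphenol | COc1ccc([C@H]2O[C@@H](c3cc(OC)c(O)c(OC)c3)[C@H](C)[C@@H]2C)cc1OC | target

**Count and risks**

Total step count: 11. Longest linear sequence: 11 steps (from 1).

Steps most likely to fail:

1. Step 6. The C1–C6 bond may ionise before the aldehyde is bound, which would erase the configuration at the benzylic carbon, or capture by the weakly nucleophilic carbonyl oxygen may be too slow for the hindered endo-aryl cyclopropane. Fallback, setting out from 9: the cyclopropane would be opened (Sc(OTf)3 or Cu(OTf)2 cat., CH2Cl2) by the more nucleophilic 3,4-dimethoxybenzyl alcohol in an SN2-type homoconjugate addition to give methyl (4S)-4-{(R)-[4-(benzyloxy)-3,5-dimethoxyphenyl][(3,4-dimethoxyphenyl)methoxy]methyl}-2-oxooxolane-3-carboxylate F1. DDQ oxidation of its veratryl CH2–O position (oxidative C–H coupling of a benzylic ether with a 1,3-dicarbonyl carbon) would then generate the same oxocarbenium ion and close the ring, returning to the route at 12.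

2. Step 4. Facial discrimination of the Z-olefin by the catalyst may be insufficient, or the copper carbene may react with the electron-rich arene. Fallback, setting out from 4: acylation with methyl malonyl chloride (pyridine, CH2Cl2) would give (2Z)-3-[4-(benzyloxy)-3,5-dimethoxyphenyl]prop-2-en-1-yl methyl propanedioate F2, and diazo transfer (p-ABSA, Et3N, MeCN) would give the corresponding methyl 2-diazopropanedioate F3. Intramolecular cyclopropanation of F3 under a chiral Cu(I)–bis(oxazoline) or Rh(II) carboxylate catalyst, which is stereospecific for the Z-olefin and delivers the lactone directly, would return to the route at 9; crystallisation of 9 would be used to raise enantiomeric purity if required.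

3. Step 9. The mono-mesylate may undergo intramolecular displacement by the neighbouring cis hydroxymethyl group, closing a second oxolane ring before the second oxygen is capped. Fallback, setting out from 14: the diol would be converted without any carbon electrophile (NaH, CS2, then MeI, THF) into O,O'-{[(2R,3S,4R,5S)-2-[4-(benzyloxy)-3,5-dimethoxyphenyl]-5-(3,4-dimethoxyphenyl)oxolane-3,4-diyl]bis(methylene)} S,S'-dimethyl bis(carbonodithioate) F4. Barton–McCombie radical deoxygenation of F4 (Bu3SnH, AIBN, refluxing xylene) would return to the route at 16, bypassing 15.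

**Further compounds**

F1 | step 6 | methyl (4S)-4-{(R)-[4-(benzyloxy)-3,5-dimethoxyphenyl][(3,4-dimethoxyphenyl)methoxy]methyl}-2-oxooxolane-3-carboxylate (C3 epimers) | COC(=O)C1C(=O)OC[C@H]1[C@H](c1cc(OC)c(OCc2ccccc2)c(OC)c1)OCc1ccc(OC)c(OC)c1
F2 | step 4 | (2Z)-3-[4-(benzyloxy)-3,5-dimethoxyphenyl]prop-2-en-1-yl methyl propanedioate | COC(=O)CC(=O)OC/C=C\c1cc(OC)c(OCc2ccccc2)c(OC)c1
F3 | step 4 | (2Z)-3-[4-(benzyloxy)-3,5-dimethoxyphenyl]prop-2-en-1-yl methyl 2-diazopropanedioate | COC(=O)C(=[N+]=[N-])C(=O)OC/C=C\c1cc(OC)c(OCc2ccccc2)c(OC)c1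
F4 | step 9 | O,O'-{[(2R,3S,4R,5S)-2-[4-(benzyloxy)-3,5-dimethoxyphenyl]-5-(3,4-dimethoxyphenyl)oxolane-3,4-diyl]bis(methylene)} S,S'-dimethyl bis(carbonodithioate) | CSC(=S)OC[C@H]1[C@H](c2cc(OC)c(OCc3ccccc3)c(OC)c2)O[C@H](c2ccc(OC)c(OC)c2)[C@H]1COC(=S)SC
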